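**Plan**

1. Retrosynthesis (numbering: C1 = CO2H, ring = O1, O2, C3–C6, side chain C7–C16, phenyl on C16): the 1,2-dioxane is opened at O1–C6 (cycloperoxymercuration) and at O2–C3 (SN2 by a peroxide); the chain is then cut at C6–C7 (Negishi), C11–C12 (boronate 1,2-shift), C3–C4 (allenylindium addition) and C9–C10 (Grignard/oxirane).
2. Enabling feature: C12 is a heteroatom-free CH(CH3) stereocenter flanked by the methylenes C11 and C13, remote from the 1,2-dioxane ring. It can therefore be carried as a configurationally stable secondary boronate while C11 becomes an α-oxygenated lithium carbenoid; two nucleophilic carbons are joined by 1,2-migration with retention at C12, and the boron left on C11 is then replaced by hydrogen.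
3. Forward: side chain C7–C16 (steps 1–9), head C1–C6 as an (E)-alkenyl iodide (steps 10–14), union at C6–C7 (step 15); the only ring, the 1,2-dioxane, closes last (O2–C3 in step 17, O1–C6 in step 19) and C1 is oxidised to the acid (step 20).
4. Stereochemistry: C12 from sparteine-controlled lithiation–borylation (step 3) and retentive migration (step 7); C8 from (S)-3-bromo-2-methylpropan-1-ol; C4 and C3 from a catalyst-set propargylic carbinol relayed by anti-selective allenylindium addition, C3 then inverted by the peroxide SN2; C6 from anti addition across the (5E)-alkene through a chair with the C4 methyl equatorial.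

Key step: step 7

**Route**

Step 1
Reactants: 1 4-phenylbut-1-ene
Product: 2 4,4,5,5-tetramethyl-2-(4-phenylbutyl)-1,3,2-dioxaborolane
Conditions: HBpin, [Ir(cod)Cl]2 (cat.), dppm (cat.), CH2Cl2, rt
Reagents that add atoms: pinacolborane, CC1(C)OBOC1(C)C
Why: Iridium-catalysed anti-Markovnikov hydroboration of a terminal alkene puts boron on the terminal carbon and creates no stereocenter.

Step 2
Reactants: 3 2,4,6-triisopropylbenzoic acid
Product: 4 ethyl 2,4,6-triisopropylbenzoate
Conditions: EtI, K2CO3, DMF, rt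
Reagents that add atoms: iodoethane, CCI
Why: O-alkylation of the carboxylate (SN2 at the primary iodide) avoids acyl substitution at the shielded carbonyl and creates no stereocenter.

Step 3
Reactants: 4 ethyl 2,4,6-triisopropylbenzoate; 2 4,4,5,5-tetramethyl-2-(4-phenylbutyl)-1,3,2-dioxaborolane
Product: 7 4,4,5,5-tetramethyl-2-[(2S)-6-phenylhexan-2-yl]-1,3,2-dioxaborolane, via lithiated benzoate 5 (not isolated), via boronate complex 6 (not isolated)
Conditions: s-BuLi, (+)-sparteine, Et2O, −78 °C; then 2, −78 °C → 35 °C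
Reagents that add atoms: none
Why: Sparteine-mediated α-lithiation (Hoppe lithiation) should give the (R)-lithiated benzoate, which borylates with retention and rearranges by 1,2-metallate shift with inversion at the carbenoid carbon (lithiation–borylation), so the diamine alone fixes the future C12 as S.

Step 4
Reactants: 8 (2S)-3-bromo-2-methylpropan-1-ol
Product: 9 [(2S)-3-bromo-2-methylpropoxy](tert-butyl)dimethylsilane
Conditions: TBSCl, imidazole, DMF, rt
Reagents that add atoms: tert-butyldimethylsilyl chloride, CC(C)(C)[Si](C)(C)Cl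
Why: Silylation of the primary alcohol protects it for the Grignard step and leaves the stereocenter (the future C8) untouched.

Step 5
Reactants: 9 [(2S)-3-bromo-2-methylpropoxy](tert-butyl)dimethylsilane
Product: 11 (4R)-5-[(tert-butyldimethylsilyl)oxy]-4-methylpentan-1-ol, via Grignard reagent 10 (not isolated)
Conditions: Mg, THF, rt; then oxirane, CuI (cat.), −30 → 0 °C; aq NH4Cl
Reagents that add atoms: oxirane, C1CO1
Why: Copper-catalysed ring opening of ethylene oxide by the primary Grignard reagent adds C10 and C11 as a hydroxyethyl unit without touching the stereocenter.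

Step 6
Reactants: 11 (4R)-5-[(tert-butyldimethylsilyl)oxy]-4-methylpentan-1-ol; 3 2,4,6-triisopropylbenzoic acid
Product: 12 (4R)-5-[(tert-butyldimethylsilyl)oxy]-4-methylpentyl 2,4,6-triisopropylbenzoate
Conditions: PPh3, DIAD, THF, 0 °C → rt
Reagents that add atoms: none
Why: Mitsunobu esterification of the primary alcohol with the hindered acid installs the benzoate that directs the later α-lithiation and involves no stereocenter.

Step 7
Reactants: 12 (4R)-5-[(tert-butyldimethylsilyl)oxy]-4-methylpentyl 2,4,6-triisopropylbenzoate; 7 4,4,5,5-tetramethyl-2-[(2S)-6-phenylhexan-2-yl]-1,3,2-dioxaborolane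
Product: 15 tert-butyl{[(2R,5S,6S)-2,6-dimethyl-10-phenyl-5-(4,4,5,5-tetramethyl-1,3,2-dioxaborolan-2-yl)decyl]oxy}dimethylsilane, via lithiated benzoate 13 (not isolated), via boronate complex 14 (not isolated)
Conditions: s-BuLi, (+)-sparteine, Et2O, −78 °C; then 7, −78 °C → 35 °C
Reagents that add atoms: none
Why: s-BuLi/(+)-sparteine removes one C11 proton next to the benzoate oxygen, the configurationally stable α-lithiated benzoate 13 adds to the boron of 7 with retention to give ate complex 14, and on warming the C12 alkyl group shifts from boron to C11 anti to the departing benzoate, which makes the C11–C12 bond. The closest known reaction type is lithiation–borylation, a Matteson-type 1,2-metallate rearrangement of an α-oxygenated organolithium with a secondary pinacol boronate, as used for joining methyl-branched chains. No ring is closed. C12 migrates with retention, so its S configuration is that of 7; the new C11 stereocenter (S, from the sparteine-selected proton and inversion at the carbenoid carbon) is temporary and disappears in step 8. The step needs lithiation at C11 only and carbon rather than oxygen migration in 14: the hindered triisopropylbenzoate resists acyl attack and is a good leaving group, the silyl ether and saturated chain of 12 offer no competing acidic or electrophilic site, and 7 has no second boron-bound carbon that could migrate.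

Step 8
Reactants: 15 tert-butyl{[(2R,5S,6S)-2,6-dimethyl-10-phenyl-5-(4,4,5,5-tetramethyl-1,3,2-dioxaborolan-2-yl)decyl]oxy}dimethylsilane
Product: 17 tert-butyl{[(2R,6S)-2,6-dimethyl-10-phenyldecyl]oxy}dimethylsilane, via phenylboronate complex 16 (not isolated)
Conditions: PhLi, Et2O, 0 °C; then Ir[dF(CF3)ppy]2(dtbbpy)PF6 (cat.), PhSH (cat.), MeOH–acetone, blue LED, rt
Reagents that add atoms: none
Why: Radical protodeboronation of the aryl boronate complex (photoredox single-electron oxidation, C–B homolysis, hydrogen-atom transfer from the thiol) should replace boron on C11 by hydrogen, making C11 a plain CH2 without involving C12 or C8.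

Step 9
Reactants: 17 tert-butyl{[(2R,6S)-2,6-dimethyl-10-phenyldecyl]oxy}dimethylsilane
Product: 18 [(5S,9R)-10-bromo-5,9-dimethyldecyl]benzene
Conditions: Ph3PBr2, CH2Cl2, 0 °C → rt
Reagents that add atoms: triphenylphosphine dibromide, BrP(Br)(c1ccccc1)(c1ccccc1)c1ccccc1
Why: Triphenylphosphine dibromide converts the primary silyl ether directly into the bromide (oxyphosphonium activation, then SN2 by bromide at the primary carbon C7), so the adjacent C8 stereocenter is not touched.

Step 10
Reactants: 19 pent-3-yn-2-one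
Product: 20 (2R)-pent-3-yn-2-ol
Conditions: RuCl[(R,R)-TsDPEN](p-cymene) (cat.), i-PrOH, rt
Reagents that add atoms: none
Why: Noyori asymmetric transfer hydrogenation of an alkynyl ketone delivers hydride to one carbonyl face under catalyst control, the (R,R)-ligand being chosen to give the R carbinol.

Step 11
Reactants: 20 (2R)-pent-3-yn-2-ol
Product: 21 (2R)-pent-3-yn-2-yl methanesulfonate
Conditions: MsCl, Et3N, CH2Cl2, −78 → 0 °C
Reagents that add atoms: methanesulfonyl chloride, CS(=O)(=O)Cl
Why: O-sulfonylation breaks no bond to the stereocenter and turns the propargylic alcohol into the electrophile for allenylmetal formation.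

Step 12
Reactants: 21 (2R)-pent-3-yn-2-yl methanesulfonate; 22 3-[(tert-butyldimethylsilyl)oxy]propanal
Product: 24 (3R,4S)-1-[(tert-butyldimethylsilyl)oxy]-4-methylhept-5-yn-3-ol, via allenylindium 23 (not isolated)
Conditions: PdCl2(dppf) (cat.), InI, THF–HMPA, rt
Reagents that add atoms: none
Why: Marshall propargylation: anti SN2′ oxidative addition of zerovalent palladium and transmetalation to indium give a chiral allenylindium that adds to the aldehyde through a cyclic SE2′ transition state, which relays the mesylate chirality to C4 (S) and sets C3 (R) anti to it.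

Step 13
Reactants: 24 (3R,4S)-1-[(tert-butyldimethylsilyl)oxy]-4-methylhept-5-yn-3-ol
Product: 25 (3R,4S)-1-[(tert-butyldimethylsilyl)oxy]-4-methylhept-5-yn-3-yl methanesulfonate
Conditions: MsCl, Et3N, CH2Cl2, 0 °C
Reagents that add atoms: methanesulfonyl chloride, CS(=O)(=O)Cl
Why: O-sulfonylation with retention at C3 installs the leaving group for step 17 and removes the free hydroxyl, which would otherwise direct the hydrozirconation to C5.

Step 14
Reactants: 25 (3R,4S)-1-[(tert-butyldimethylsilyl)oxy]-4-methylhept-5-yn-3-yl methanesulfonate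
Product: 27 (3R,4S,5E)-1-[(tert-butyldimethylsilyl)oxy]-6-iodo-4-methylhept-5-en-3-yl methanesulfonate, via alkenylzirconocene 26 (not isolated)
Conditions: Cp2Zr(H)Cl, THF, 50 °C; then I2, 0 °C
Reagents that add atoms: iodine, II
Why: Hydrozirconation of the 2-alkyne (syn addition, zirconium settling on the less hindered methyl-bearing carbon C6) followed by iododezirconation with retention should give the (E)-2-iodoalkene with iodine trans to C4.

Step 15
Reactants: 18 [(5S,9R)-10-bromo-5,9-dimethyldecyl]benzene; 27 (3R,4S,5E)-1-[(tert-butyldimethylsilyl)oxy]-6-iodo-4-methylhept-5-en-3-yl methanesulfonate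
Product: 29 (3R,4S,5E,8R,12S)-1-[(tert-butyldimethylsilyl)oxy]-4,6,8,12-tetramethyl-16-phenylhexadec-5-en-3-yl methanesulfonate, via alkylzinc bromide 28 (not isolated)
Conditions: Zn, LiCl, THF, 50 °C; then 27, Pd(PPh3)4 (cat.), rt
Reagents that add atoms: none
Why: Negishi sp3–sp2 cross-coupling joins C7 to C6 with retention of the alkene geometry, so C7 ends trans to C4 (5E), and the secondary mesylate and silyl ether are inert to the alkylzinc halide and the palladium catalyst.

Step 16
Reactants: 30 2,3-dimethylbut-2-ene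
Product: 31 2-hydroperoxy-2-methoxypropane
Conditions: O3, MeOH–CH2Cl2, −78 °C
Reagents that add atoms: ozone, [O-][O+]=O; methanol, CO
Why: Ozonolysis in methanol traps the acetone carbonyl oxide (Criegee intermediate) as the α-methoxy hydroperoxide, a monoprotected hydrogen peroxide with no stereocenter.

Step 17
Reactants: 29 (3R,4S,5E,8R,12S)-1-[(tert-butyldimethylsilyl)oxy]-4,6,8,12-tetramethyl-16-phenylhexadec-5-en-3-yl methanesulfonate; 31 2-hydroperoxy-2-methoxypropane
Product: 32 tert-butyl({(3S,4S,5E,8R,12S)-3-[(2-methoxypropan-2-yl)peroxy]-4,6,8,12-tetramethyl-16-phenylhexadec-5-en-1-yl}oxy)dimethylsilane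
Conditions: CsOH·H2O, DMF, 0 °C → rt
Reagents that add atoms: none
Why: SN2 alkylation of the cesium peroxide, an α-effect nucleophile of low basicity, by the secondary mesylate should form the O2–C3 bond with inversion, turning C3 from R to S.

Step 18
Reactants: 32 tert-butyl({(3S,4S,5E,8R,12S)-3-[(2-methoxypropan-2-yl)peroxy]-4,6,8,12-tetramethyl-16-phenylhexadec-5-en-1-yl}oxy)dimethylsilane
Product: 33 (3S,4S,5E,8R,12S)-1-[(tert-butyldimethylsilyl)oxy]-4,6,8,12-tetramethyl-16-phenylhexadec-5-en-3-yl hydroperoxide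
Conditions: AcOH–H2O–THF, rt
Reagents that add atoms: none
Why: Mild acid hydrolysis of the mixed peroxyketal frees the secondary hydroperoxide without breaking the C3–O bond, and the acid is too weak to protonate the alkene or to cleave the silyl ether quickly.

Step 19
Reactants: 33 (3S,4S,5E,8R,12S)-1-[(tert-butyldimethylsilyl)oxy]-4,6,8,12-tetramethyl-16-phenylhexadec-5-en-3-yl hydroperoxide
Product: 35 tert-butyl{2-[(3S,4S,6R)-6-[(2R,6S)-2,6-dimethyl-10-phenyldecyl]-4,6-dimethyl-1,2-dioxan-3-yl]ethoxy}dimethylsilane, via organomercurial 34 (not isolated)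
Conditions: Hg(OAc)2, CH2Cl2, 0 °C → rt; then NaBH4, aq NaOH, 0 °C
Reagents that add atoms: none
Why: Cycloperoxymercuration closes the ring by Markovnikov 6-endo-trig attack of the hydroperoxide on C6 anti to mercury through a chair with the C4 methyl equatorial (allylic strain and avoidance of a syn-diaxial methyl pair), so the (5E) geometry places C7 equatorial and cis to the C4 methyl (C6 = R), and hydridodemercuration then replaces mercury on C5 by hydrogen.

Step 20
Reactants: 35 tert-butyl{2-[(3S,4S,6R)-6-[(2R,6S)-2,6-dimethyl-10-phenyldecyl]-4,6-dimethyl-1,2-dioxan-3-yl]ethoxy}dimethylsilane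
Product: 38 2-[(3S,4S,6R)-6-[(2R,6S)-2,6-dimethyl-10-phenyldecyl]-4,6-dimethyl-1,2-dioxan-3-yl]acetic acid, via alcohol 36 (not isolated), via aldehyde 37 (not isolated)
Conditions: CrO3, H2SO4, acetone–H2O, 0 °C
Reagents that add atoms: water, O
Why: Jones oxidation: the aqueous acid cleaves the primary silyl ether and chromic acid oxidises the alcohol through the aldehyde hydrate to the acid, conditions a dialkyl peroxide should tolerate and that touch no stereocenter.

**Compound list**

1 | 4-phenylbut-1-ene | C=CCCc1ccccc1 | starting material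
2 | 4,4,5,5-tetramethyl-2-(4-phenylbutyl)-1,3,2-dioxaborolane | CC1(C)OB(CCCCc2ccccc2)OC1(C)C | intermediate
3 | 2,4,6-triisopropylbenzoic acid | CC(C)c1cc(C(C)C)c(C(=O)O)c(C(C)C)c1 | starting material
4 | ethyl 2,4,6-triisopropylbenzoate | CCOC(=O)c1c(C(C)C)cc(C(C)C)cc1C(C)C | intermediate
5 | (1R)-1-lithioethyl 2,4,6-triisopropylbenzoate (sparteine complex) | C[C@@H]([Li])OC(=O)c1c(C(C)C)cc(C(C)C)cc1C(C)C | intermediate
6 | lithium (4-phenylbutyl)(pinacolato)[(1R)-1-(2,4,6-triisopropylbenzoyloxy)ethyl]borate | [Li+].C[C@H](OC(=O)c1c(C(C)C)cc(C(C)C)cc1C(C)C)[B-]1(CCCCc2ccccc2)OC(C)(C)C(C)(C)O1 | intermediate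
7 | 4,4,5,5-tetramethyl-2-[(2S)-6-phenylhexan-2-yl]-1,3,2-dioxaborolane | C[C@@H](CCCCc1ccccc1)B1OC(C)(C)C(C)(C)O1 | intermediate
8 | (2S)-3-bromo-2-methylpropan-1-ol | OC[C@H](C)CBr | starting material
9 | [(2S)-3-bromo-2-methylpropoxy](tert-butyl)dimethylsilane | CC(C)(C)[Si](C)(C)OC[C@H](C)CBr | intermediate
10 | {(2S)-3-[(tert-butyldimethylsilyl)oxy]-2-methylpropyl}magnesium bromide | CC(C)(C)[Si](C)(C)OC[C@H](C)C[Mg]Br | intermediate
11 | (4R)-5-[(tert-butyldimethylsilyl)oxy]-4-methylpentan-1-ol | CC(C)(C)[Si](C)(C)OC[C@H](C)CCCO | intermediate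
12 | (4R)-5-[(tert-butyldimethylsilyl)oxy]-4-methylpentyl 2,4,6-triisopropylbenzoate | CC(C)(C)[Si](C)(C)OC[C@H](C)CCCOC(=O)c1c(C(C)C)cc(C(C)C)cc1C(C)C | intermediate
13 | (1R,4R)-5-[(tert-butyldimethylsilyl)oxy]-1-lithio-4-methylpentyl 2,4,6-triisopropylbenzoate (sparteine complex) | CC(C)(C)[Si](C)(C)OC[C@H](C)CC[C@@H]([Li])OC(=O)c1c(C(C)C)cc(C(C)C)cc1C(C)C | intermediate
14 | lithium {(1R,4R)-5-[(tert-butyldimethylsilyl)oxy]-4-methyl-1-(2,4,6-triisopropylbenzoyloxy)pentyl}[(2S)-6-phenylhexan-2-yl](pinacolato)borate | [Li+].CC(C)(C)[Si](C)(C)OC[C@H](C)CC[C@H](OC(=O)c1c(C(C)C)cc(C(C)C)cc1C(C)C)[B-]1([C@@H](C)CCCCc2ccccc2)OC(C)(C)C(C)(C)O1 | intermediate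
15 | tert-butyl{[(2R,5S,6S)-2,6-dimethyl-10-phenyl-5-(4,4,5,5-tetramethyl-1,3,2-dioxaborolan-2-yl)decyl]oxy}dimethylsilane | CC(C)(C)[Si](C)(C)OC[C@H](C)CC[C@H](B1OC(C)(C)C(C)(C)O1)[C@@H](C)CCCCc1ccccc1 | intermediate
16 | lithium {(2R,5S,6S)-1-[(tert-butyldimethylsilyl)oxy]-2,6-dimethyl-10-phenyldecan-5-yl}(phenyl)(pinacolato)borate | [Li+].CC(C)(C)[Si](C)(C)OC[C@H](C)CC[C@H]([B-]1(c2ccccc2)OC(C)(C)C(C)(C)O1)[C@@H](C)CCCCc1ccccc1 | intermediate
17 | tert-butyl{[(2R,6S)-2,6-dimethyl-10-phenyldecyl]oxy}dimethylsilane | CC(C)(C)[Si](C)(C)OC[C@H](C)CCC[C@@H](C)CCCCc1ccccc1 | intermediate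
18 | [(5S,9R)-10-bromo-5,9-dimethyldecyl]benzene | BrC[C@H](C)CCC[C@@H](C)CCCCc1ccccc1 | intermediate
19 | pent-3-yn-2-one | CC#CC(C)=O | starting material
20 | (2R)-pent-3-yn-2-ol | CC#C[C@@H](C)O | intermediate
21 | (2R)-pent-3-yn-2-yl methanesulfonate | CC#C[C@@H](C)OS(C)(=O)=O | intermediate
22 | 3-[(tert-butyldimethylsilyl)oxy]propanal | O=CCCO[Si](C)(C)C(C)(C)C | starting material
23 | iodo(methanesulfonato)[(aS)-penta-2,3-dien-2-yl]indium (metal anti to the departed mesylate) | [H]C(C)=[C@]=C(C)[In](I)OS(C)(=O)=O | intermediate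
24 | (3R,4S)-1-[(tert-butyldimethylsilyl)oxy]-4-methylhept-5-yn-3-ol | CC#C[C@H](C)[C@H](O)CCO[Si](C)(C)C(C)(C)C | intermediate
25 | (3R,4S)-1-[(tert-butyldimethylsilyl)oxy]-4-methylhept-5-yn-3-yl methanesulfonate | CC#C[C@H](C)[C@H](OS(C)(=O)=O)CCO[Si](C)(C)C(C)(C)C | intermediate
26 | chlorobis(cyclopentadienyl){(2E,4S,5R)-7-[(tert-butyldimethylsilyl)oxy]-5-(methanesulfonyloxy)-4-methylhept-2-en-2-yl}zirconium (cyclopentadienyl rings drawn σ-bonded) | C/C([Zr](Cl)(C1C=CC=C1)C1C=CC=C1)=C\[C@H](C)[C@H](OS(C)(=O)=O)CCO[Si](C)(C)C(C)(C)C | intermediate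
27 | (3R,4S,5E)-1-[(tert-butyldimethylsilyl)oxy]-6-iodo-4-methylhept-5-en-3-yl methanesulfonate | C/C(I)=C\[C@H](C)[C@H](OS(C)(=O)=O)CCO[Si](C)(C)C(C)(C)C | intermediate
28 | bromo[(2R,6S)-2,6-dimethyl-10-phenyldecyl]zinc | Br[Zn]C[C@H](C)CCC[C@@H](C)CCCCc1ccccc1 | intermediate
29 | (3R,4S,5E,8R,12S)-1-[(tert-butyldimethylsilyl)oxy]-4,6,8,12-tetramethyl-16-phenylhexadec-5-en-3-yl methanesulfonate | C/C(C[C@H](C)CCC[C@@H](C)CCCCc1ccccc1)=C\[C@H](C)[C@H](OS(C)(=O)=O)CCO[Si](C)(C)C(C)(C)C | intermediate
30 | 2,3-dimethylbut-2-ene | CC(C)=C(C)C | starting material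
31 | 2-hydroperoxy-2-methoxypropane | COC(C)(C)OO | intermediate
32 | tert-butyl({(3S,4S,5E,8R,12S)-3-[(2-methoxypropan-2-yl)peroxy]-4,6,8,12-tetramethyl-16-phenylhexadec-5-en-1-yl}oxy)dimethylsilane | C/C(C[C@H](C)CCC[C@@H](C)CCCCc1ccccc1)=C\[C@H](C)[C@@H](OOC(C)(C)OC)CCO[Si](C)(C)C(C)(C)C | intermediate
33 | (3S,4S,5E,8R,12S)-1-[(tert-butyldimethylsilyl)oxy]-4,6,8,12-tetramethyl-16-phenylhexadec-5-en-3-yl hydroperoxide | C/C(C[C@H](C)CCC[C@@H](C)CCCCc1ccccc1)=C\[C@H](C)[C@@H](OO)CCO[Si](C)(C)C(C)(C)C | intermediate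
34 | (acetato){(3S,4R,5S,6R)-3-{2-[(tert-butyldimethylsilyl)oxy]ethyl}-6-[(2R,6S)-2,6-dimethyl-10-phenyldecyl]-4,6-dimethyl-1,2-dioxan-5-yl}mercury | C[C@@H](CCCCc1ccccc1)CCC[C@@H](C)C[C@]1(C)[C@@H]([Hg]OC(C)=O)[C@H](C)[C@H](CCO[Si](C)(C)C(C)(C)C)OO1 | intermediate
35 | tert-butyl{2-[(3S,4S,6R)-6-[(2R,6S)-2,6-dimethyl-10-phenyldecyl]-4,6-dimethyl-1,2-dioxan-3-yl]ethoxy}dimethylsilane | C[C@@H](CCCCc1ccccc1)CCC[C@@H](C)C[C@]1(C)C[C@H](C)[C@H](CCO[Si](C)(C)C(C)(C)C)OO1 | intermediate
36 | 2-[(3S,4S,6R)-6-[(2R,6S)-2,6-dimethyl-10-phenyldecyl]-4,6-dimethyl-1,2-dioxan-3-yl]ethan-1-ol | C[C@@H](CCCCc1ccccc1)CCC[C@@H](C)C[C@]1(C)C[C@H](C)[C@H](CCO)OO1 | intermediate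
37 | 2-[(3S,4S,6R)-6-[(2R,6S)-2,6-dimethyl-10-phenyldecyl]-4,6-dimethyl-1,2-dioxan-3-yl]acetaldehyde | C[C@@H](CCCCc1ccccc1)CCC[C@@H](C)C[C@]1(C)C[C@H](C)[C@H](CC=O)OO1 | intermediate
38 | 2-[(3S,4S,6R)-6-[(2R,6S)-2,6-dimethyl-10-phenyldecyl]-4,6-dimethyl-1,2-dioxan-3-yl]acetic acid | C[C@@H](CCCCc1ccccc1)CCC[C@@H](C)C[C@]1(C)C[C@H](C)[C@H](CC(=O)O)OO1 | target

**Summary**

Total step count: 20.
Longest linear sequence: 11 steps (steps 4, 5, 6, 7, 8, 9, 15, 17, 18, 19, 20, from 8 to 38).

Steps most likely to fail, riskiest first: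

Step 17. The intermolecular peroxide substitution may lose to E2 elimination, because the C4 hydrogen is allylic and leads to a conjugated diene, and SN2 at the β-branched secondary carbon is slow. The fallback sets out from 29 and brings the O–O unit in at C6 instead. Mukaiyama–Isayama hydroperoxysilylation (Co(thd)2, O2, Et3SiH, ClCH2CH2Cl, rt) should give (3R,4S,6R,8R,12S)-1-[(tert-butyldimethylsilyl)oxy]-4,6,8,12-tetramethyl-16-phenyl-6-[(triethylsilyl)peroxy]hexadecan-3-yl methanesulfonate F1 together with its C6 epimer, since oxygen capture by the tertiary C6 radical is not face-selective. Bu4NF in THF then frees the peroxide anion, which closes the ring by intramolecular SN2 at C3 with inversion and also removes the silyl ether. After chromatographic removal of the 6-epimer this returns to the route at alcohol 36, which is oxidised as in step 20; the price is the loss of stereocontrol at C6.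

Step 19. Ring closure may lose regiocontrol (5-exo attack at C5), and the O–O bond may be lost by fragmentation of the β-peroxyalkyl radical during reductive demercuration. The fallback sets out from 33. N-Iodosuccinimide in CH2Cl2 at 0 °C should give, by the same anti 6-endo closure, the isolable tert-butyl{2-[(3S,4R,5S,6R)-6-[(2R,6S)-2,6-dimethyl-10-phenyldecyl]-5-iodo-4,6-dimethyl-1,2-dioxan-3-yl]ethoxy}dimethylsilane F2, which can be purified and checked before reduction. Bu3SnH with Et3B/air at 0 °C then replaces iodine by hydrogen in a fast radical chain and returns to the route at 35.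

Step 7. Ate-complex formation may be incomplete or the 1,2-migration sluggish with the hindered secondary boronic ester, leading to decomposition of the lithiated benzoate. The fallback sets out from 11 and replaces the boron chemistry by a stereoinvertive substitution. CBr4/PPh3 gives tert-butyl{[(2R)-5-bromo-2-methylpentyl]oxy}dimethylsilane F3, which is converted with Mg in THF into {(4R)-5-[(tert-butyldimethylsilyl)oxy]-4-methylpentyl}magnesium bromide F4. Separately, commercial (R)-2-methyloxirane is opened at its CH2 by 3-phenylpropylmagnesium bromide (CuI cat.) to (2R)-6-phenylhexan-2-ol F5, which TsCl/pyridine converts into (2R)-6-phenylhexan-2-yl 4-methylbenzenesulfonate F6. Copper-catalysed SN2 alkyl–alkyl coupling of F4 with F6 (CuI, TMEDA, LiOMe, THF, 0 °C) inverts the carbinol carbon to the S-configured C12 and returns to the route at 17, bypassing steps 7 and 8.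

Further compounds
F1 | step 17 | (3R,4S,6R,8R,12S)-1-[(tert-butyldimethylsilyl)oxy]-4,6,8,12-tetramethyl-16-phenyl-6-[(triethylsilyl)peroxy]hexadecan-3-yl methanesulfonate | C[C@@H](CCCCc1ccccc1)CCC[C@@H](C)C[C@@](C)(OO[Si](CC)(CC)CC)C[C@H](C)[C@H](OS(C)(=O)=O)CCO[Si](C)(C)C(C)(C)C
F2 | step 19 | tert-butyl{2-[(3S,4R,5S,6R)-6-[(2R,6S)-2,6-dimethyl-10-phenyldecyl]-5-iodo-4,6-dimethyl-1,2-dioxan-3-yl]ethoxy}dimethylsilane | C[C@@H](CCCCc1ccccc1)CCC[C@@H](C)C[C@]1(C)[C@@H](I)[C@H](C)[C@H](CCO[Si](C)(C)C(C)(C)C)OO1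
F3 | step 7 | tert-butyl{[(2R)-5-bromo-2-methylpentyl]oxy}dimethylsilane | CC(C)(C)[Si](C)(C)OC[C@H](C)CCCBr
F4 | step 7 | {(4R)-5-[(tert-butyldimethylsilyl)oxy]-4-methylpentyl}magnesium bromide | CC(C)(C)[Si](C)(C)OC[C@H](C)CCC[Mg]Br
F5 | step 7 | (2R)-6-phenylhexan-2-ol | C[C@@H](O)CCCCc1ccccc1
F6 | step 7 | (2R)-6-phenylhexan-2-yl 4-methylbenzenesulfonate | C[C@@H](OS(=O)(=O)c1ccc(C)cc1)CCCCc1ccccc1
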